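(The runs are simulated with made-up constants; scatter was added.)

common to all: E 0.050 M

| flask | G | remark | time |
|---|---|---|---|
| eta | 1.2 equiv | run made earlier |  |
| theta | 1.3 equiv | run made earlier |  |
| gamma | 1.9 equiv | run made earlier |  |
| amber | 1.10 equiv |  | 2.0 h |
| red | 1.70 equiv |  | 2.0 h |

| run | time / min | E / % | Q / % | J / % | Z / % |
|---|---|---|---|---|---|
| eta | 5.00 | 10.0 | 39.0 | 2.5 | 49.9 |
| eta | 15.0 | 1.2 | 41.9 | 6.1 | 50.7 |
| eta | 30.0 | 0.5 | 44.6 | 7.3 | 49.1 |
| eta | 40.0 | 1.2 | 42.8 | 7.2 | 47.9 |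
| eta | 60.0 | 0 | 44.2 | 8.7 | 46.9 |
| theta | 12.0 | 0 | 39.2 | 5.2 | 56.0 |
| theta | 25.0 | 0.1 | 38.7 | 6.6 | 54.6 |
| theta | 40.0 | 0 | 41.1 | 7.2 | 52.2 |
| theta | 50.0 | 0 | 40.8 | 9.2 | 51.8 |
| theta | 60.0 | 0 | 39.8 | 9.6 | 50.1 |
| gamma | 12.0 | 0.7 | 27.0 | 5.4 | 68.3 |
| gamma | 25.0 | 1.5 | 24.7 | 4.9 | 64.7 |
| gamma | 40.0 | 0 | 25.8 | 8.0 | 64.5 |
| gamma | 50.0 | 0.3 | 25.3 | 9.2 | 63.7 |
| gamma | 60.0 | 0.3 | 25.6 | 11.8 | 63.4 |

(each reading ± 1 percentage point)

1. which of these there is most of at the end, counted by the E in it, amber (E / J / Q / Z)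
2. which of these there is most of at the end, counted by the E in it, red (E / J / Q / Z)
3. final amount of the leader among these, as a percentage of the E charged, in amber
4. final amount of the leader among these, as a percentage of the E charged, in red

- Z is meant together with its D
- solid, in amounts per volume of the solution: D
- steps under discussion: E + G -> Z; E + G -> Q; Z -> J; G -> X; D <-> Z

- If E has two exits, the Z side (Z with its D, plus the J made from it) and Q, then two amounts matter: the [G] present and a split concentration K. Their ratio [G]/K, the selectivity factor, gives the odds of Z side against Q.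
- The split comes early: in eta, E already reads 1.2% at 15.0 min.
- Gamma's Q averages 25.7%. At the mean [G] of that run, this gives a first K of 0.0242 M.
- But [G] falls as E goes. Adding the odds along that fall gives [Q] = K ln(([G]start + K)/([G]end + K)). I put the first K into the logarithm and go round once: the split concentration, the [G] at which E leaves equally by both exits, reads 0.0236 M.
- For theta this gives 39.2% of Q; its readings average 39.9%.
- My Q is 47.7% in amber and 29.1% in red. Extending theta's straight rise, J reaches 15.1%. So Z is 37.2% in amber, less than Q, and 55.8% in red, more than Q.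
- The forecast says Q at 47% in amber and Z at 55% in red, holding that “Z formation is higher order in G than Q formation”.
- The flask gives Q at 48.6% in amber and Z at 55.0% in red. K puts amber's starting odds at 2.33; the flask starts at 2.3.
- In amber, half of the Q turnover stands by 1.75 min and 97% by 0.200 h. Then Z → J runs on while D stands: from 1.00 h to 2.00 h, Z goes from 42.5% to 37.7%, J from 8.93% to 13.7%, and D from 37.2% to 32.4%.

    E + G → Z (k = 0.160 M⁻¹ s⁻¹)
    E + G → Q, rate k2*[E] as long as [G] is above zero (k = 0.00380 s⁻¹)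
    Z → J (k = 2.50 × 10⁻⁴ s⁻¹)
    G → X (k = 1.50 × 10⁻⁴ s⁻¹)
    D ⇌ Z, rate k5*(cs5 - [Z]) while solid is left; crystals form when [Z] > cs5 (solubility = 2.90 mM, k = 0.00250 s⁻¹)

- A neighbour of amber has 0.280 equiv of G, the limiting reagent, so I set [G]end to zero: K gives Q 22.0% and E left 72.0%. This neighbour ends with Q 21.9%, E 72.1%, G 0%: there the leader is E, not Q.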